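**Retrosynthetic overview**
1. Last step: the cis oxirane C1–C10 by reagent-controlled Shi epoxidation of a Z-cyclodecene; before it, the ten-membered carbocycle by ring-closing metathesis at C1=C10 of a seco diene that already carries both angelates.
2. The trans oxirane C4–C5 by Sharpless epoxidation of the C6 allylic alcohol; the C6 carbinol by 1,3-syn reduction of a C6 ketone.
3. The γ-lactone with C7, C8 and C11 in one step: a proposed organocatalytic oxa-Michael/aldol annulation of pyruvic acid onto the less hindered arm of an achiral cross-conjugated dienone (first stereocentres).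
4. The dienone from an E-alkenylalane (carboalumination of an enyne) and a dienoyl chloride (cross-metathesis of acrylic acid).
5. Ring order: lactone, C4–C5 oxirane, carbocycle, C1–C10 oxirane.

Assumption (one line): germacrane labels are used throughout (ring C1–C10; C11 lactone α-carbon, C12 lactone C=O, C13/C14/C15 the methyls on C11/C10/C4; lactone oxygen on C8, angelates on the oxygens of C6 and C11), and hex-1-en-5-yne and angelic anhydride are taken as purchasable.

**Route**

Step 1
Reactants: 1 acrylic acid; 2 2-methylpenta-1,4-diene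
Product: 3 (2E)-5-methylhexa-2,5-dienoic acid
Conditions: 2 (3 equiv), second-generation Hoveyda–Grubbs catalyst RuCl2(H2IMes)(=CH-C6H4-2-OiPr) (2 mol%), 1,4-benzoquinone (10 mol%), CH2Cl2, 40 °C
Reagents that add atoms: none
Why: Olefin cross-metathesis pairs the electron-poor acrylic acid with the monosubstituted olefin of 2 (the 1,1-disubstituted end is inert) and gives the conjugated acid as the E isomer; no stereocentre.

Step 2
Reactants: 3 (2E)-5-methylhexa-2,5-dienoic acid; 4 hex-1-en-5-yne
Product: 7 (4E,7E)-2,8-dimethyldodeca-1,4,7,11-tetraen-6-one, via alkenylalane 5 (not isolated), via acid chloride 6 (not isolated)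
Conditions: 4, AlMe3 (2 equiv), Cp2ZrCl2 (20 mol%), CH2Cl2, 0 °C to rt, then volatiles off in vacuo; 3, Me2C=C(Cl)NMe2, CH2Cl2, 0 °C; both combined, Pd(PPh3)4 (5 mol%), THF, 0 °C to rt
Reagents that add atoms: trimethylaluminium, C[Al](C)C (one methyl stays as C15; the AlMe2 group is held only in 5); 1-chloro-N,N,2-trimethylprop-1-en-1-amine, CC(C)=C(Cl)N(C)C (its chlorine is held only in 6)
Why: Negishi zirconium-catalysed syn-carboalumination of the alkyne (the alkene is untouched) fixes the E trisubstituted olefin, and palladium-catalysed acylation of the alkenylalane by the neutral-made acid chloride (Negishi acylation) goes with retention; no stereocentre.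

Step 3
Reactants: 7 (4E,7E)-2,8-dimethyldodeca-1,4,7,11-tetraen-6-one; 8 pyruvic acid
Product: 10 (3R,4R,5R)-3-hydroxy-3-methyl-4-[(2E)-3-methylhepta-2,6-dienoyl]-5-(2-methylprop-2-en-1-yl)oxolan-2-one, via pyruvate ester 9 (not isolated)
Conditions: 8 (1.5 equiv, slow addition), squaramide from 9-amino-9-deoxy-epi-quinidine and 3,5-bis(trifluoromethyl)aniline (10 mol%), toluene, 0 °C to rt
Reagents that add atoms: none
Why: Proposed new method: the quinuclidine of the catalyst takes the proton of 8 and the squaramide N–H bonds hold the less substituted enone arm, so the carboxylate adds reversibly to the C8 face that gives 8R (oxa-Michael addition; the β,β-disubstituted C4=C5 arm is too hindered), and the enolate so formed closes at once on the activated pyruvate ketone (5-exo aldol) with the acyl group trans to the C8 side chain and, through a hydrogen-bonded closed transition state, cis to the new hydroxyl, which pulls the equilibrium to the lactone; the closest known reactions are organocatalytic oxa-Michael/aldol domino annulations and base-mediated intramolecular aldol lactonisations of β-acyloxy ketones.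

Step 4
Reactants: 10 (3R,4R,5R)-3-hydroxy-3-methyl-4-[(2E)-3-methylhepta-2,6-dienoyl]-5-(2-methylprop-2-en-1-yl)oxolan-2-one
Product: 11 (3R,4R,5R)-3-hydroxy-4-[(1R,2E)-1-hydroxy-3-methylhepta-2,6-dien-1-yl]-3-methyl-5-(2-methylprop-2-en-1-yl)oxolan-2-one
Conditions: Et2BOMe (1.1 equiv), THF/MeOH 4:1, −78 °C; NaBH4 (1.2 equiv), −78 °C; MeOH co-evaporation
Reagents that add atoms: none
Why: Narasaka–Prasad reduction: Et2BOMe ties the C11 hydroxyl and the C6 ketone into a six-membered boron chelate cis-fused to the lactone, and NaBH4 attacks 1,2 from its convex face to give the 1,3-syn diol, i.e. the (1R) allylic carbinol at C6.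

Step 5
Reactants: 11 (3R,4R,5R)-3-hydroxy-4-[(1R,2E)-1-hydroxy-3-methylhepta-2,6-dien-1-yl]-3-methyl-5-(2-methylprop-2-en-1-yl)oxolan-2-one
Product: 12 (3R,4R,5R)-4-{(S)-[(2S,3S)-3-(but-3-en-1-yl)-3-methyloxiran-2-yl](hydroxy)methyl}-3-hydroxy-3-methyl-5-(2-methylprop-2-en-1-yl)oxolan-2-one
Conditions: Ti(OiPr)4 (20 mol%), L-(+)-diisopropyl tartrate (24 mol%), tBuOOH (2 equiv, in decane), 4 Å molecular sieves, CH2Cl2, −20 °C
Reagents that add atoms: tert-butyl hydroperoxide, CC(C)(C)OO
Why: Sharpless asymmetric epoxidation of the secondary allylic alcohol: L-(+)-tartrate delivers oxygen to the face that gives the (4S,5S) oxirane (the sense known for E-3-methylalk-2-en-1-ols), which for this C6 configuration is the fast erythro (matched) mode, and only the allylic olefin reacts.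

Step 6
Reactants: 12 (3R,4R,5R)-4-{(S)-[(2S,3S)-3-(but-3-en-1-yl)-3-methyloxiran-2-yl](hydroxy)methyl}-3-hydroxy-3-methyl-5-(2-methylprop-2-en-1-yl)oxolan-2-one; 13 angelic anhydride [(2Z)-2-methylbut-2-enoic anhydride]
Product: 14 (3R,4S,5R)-4-{(S)-[(2S,3S)-3-(but-3-en-1-yl)-3-methyloxiran-2-yl][(2Z)-2-methylbut-2-enoyloxy]methyl}-3-methyl-5-(2-methylprop-2-en-1-yl)-2-oxooxolan-3-yl (2Z)-2-methylbut-2-enoate
Conditions: LiN(SiMe3)2 (2.2 equiv), THF, −78 °C; 13 (4 equiv), −78 to −20 °C; aq. NH4Cl
Reagents that add atoms: none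
Why: Acylation of the secondary and the tertiary lithium alkoxide by the anhydride (nucleophilic acyl substitution) needs no nucleophilic catalyst or heat, so the Z geometry of the angelate is kept, and the low temperature suppresses Payne rearrangement and translactonisation; no new stereocentre.

Step 7
Reactants: 14 (the seco diene bis-angelate of step 6)
Product: 15 (1(10)Z,4S,5S,6S,7S,8R,11R)-4,5-epoxy-6,11-bis[(2Z)-2-methylbut-2-enoyloxy]germacr-1(10)-en-12,8-olide
Conditions: second-generation Grubbs catalyst RuCl2(H2IMes)(PCy3)(=CHPh) (10 mol%), toluene (1 mM), 80 °C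
Reagents that add atoms: none
Why: Ring-closing metathesis joins the monosubstituted and the 1,1-disubstituted olefin (the trisubstituted angelate olefins are inert), and the ten-membered ring takes the new trisubstituted olefin as the less strained Z isomer.

Step 8
Reactants: 15 (1(10)Z,4S,5S,6S,7S,8R,11R)-4,5-epoxy-6,11-bis[(2Z)-2-methylbut-2-enoyloxy]germacr-1(10)-en-12,8-olide
Product: 16 (1R,4S,5S,6S,7S,8R,10S,11R)-1,10:4,5-diepoxy-6,11-bis[(2Z)-2-methylbut-2-enoyloxy]germacran-12,8-olide (CNP0219924.1)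
Conditions: D-fructose-derived Shi ketone (30 mol%), KHSO5 (as Oxone), K2CO3, Bu4NHSO4, MeCN/CH2(OMe)2/aq. Na2B4O7 buffer (pH 10.5), 0 °C
Reagents that add atoms: potassium peroxymonosulfate, [K+].[O-]S(=O)(=O)OO
Why: Shi asymmetric epoxidation: the chiral dioxirane adds through its spiro transition state to the only electron-rich olefin on the face that makes C1 R (and so C10 S, cis oxirane), while the electron-poor angelate olefins do not react.

**Compound list**
1 | acrylic acid | C=CC(=O)O | starting material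
2 | 2-methylpenta-1,4-diene | C=CCC(C)=C | starting material
3 | (2E)-5-methylhexa-2,5-dienoic acid | CC(=C)C/C=C/C(=O)O | intermediate
4 | hex-1-en-5-yne | C=CCCC#C | starting material
5 | dimethyl[(1E)-2-methylhexa-1,5-dien-1-yl]alane (alkenylalane) | C=CCC/C(C)=C/[Al](C)C | intermediate
6 | (2E)-5-methylhexa-2,5-dienoyl chloride (acid chloride) | CC(=C)C/C=C/C(=O)Cl | intermediate
7 | (4E,7E)-2,8-dimethyldodeca-1,4,7,11-tetraen-6-one | C=CCC/C(C)=C/C(=O)/C=C/CC(C)=C | intermediate
8 | pyruvic acid | CC(=O)C(=O)O | starting material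
9 | (4R,7E)-2,8-dimethyl-6-oxododeca-1,7,11-trien-4-yl 2-oxopropanoate (pyruvate ester) | CC(=O)C(=O)O[C@H](CC(C)=C)CC(=O)/C=C(\C)CCC=C | intermediate
10 | (3R,4R,5R)-3-hydroxy-3-methyl-4-[(2E)-3-methylhepta-2,6-dienoyl]-5-(2-methylprop-2-en-1-yl)oxolan-2-one | O=C(/C=C(\C)CCC=C)[C@@H]1[C@@H](CC(C)=C)OC(=O)[C@]1(C)O | intermediate
11 | (3R,4R,5R)-3-hydroxy-4-[(1R,2E)-1-hydroxy-3-methylhepta-2,6-dien-1-yl]-3-methyl-5-(2-methylprop-2-en-1-yl)oxolan-2-one | O[C@H](/C=C(\C)CCC=C)[C@@H]1[C@@H](CC(C)=C)OC(=O)[C@]1(C)O | intermediate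
12 | (3R,4R,5R)-4-{(S)-[(2S,3S)-3-(but-3-en-1-yl)-3-methyloxiran-2-yl](hydroxy)methyl}-3-hydroxy-3-methyl-5-(2-methylprop-2-en-1-yl)oxolan-2-one | O[C@H]([C@@H]1O[C@@]1(C)CCC=C)[C@@H]1[C@@H](CC(C)=C)OC(=O)[C@]1(C)O | intermediate
13 | angelic anhydride, (2Z)-2-methylbut-2-enoic anhydride | C/C=C(/C)C(=O)OC(=O)/C(C)=C\C | starting material
14 | (3R,4S,5R)-4-{(S)-[(2S,3S)-3-(but-3-en-1-yl)-3-methyloxiran-2-yl][(2Z)-2-methylbut-2-enoyloxy]methyl}-3-methyl-5-(2-methylprop-2-en-1-yl)-2-oxooxolan-3-yl (2Z)-2-methylbut-2-enoate | C/C=C(/C)C(=O)O[C@H]([C@@H]1O[C@@]1(C)CCC=C)[C@@H]1[C@@H](CC(C)=C)OC(=O)[C@]1(C)OC(=O)/C(C)=C\C | intermediate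
15 | (1(10)Z,4S,5S,6S,7S,8R,11R)-4,5-epoxy-6,11-bis[(2Z)-2-methylbut-2-enoyloxy]germacr-1(10)-en-12,8-olide | C/C=C(/C)C(=O)O[C@H]1[C@@H]2[C@@H](C/C(C)=C\CC[C@]3(C)O[C@@H]13)OC(=O)[C@]2(C)OC(=O)/C(C)=C\C | intermediate
16 | (1R,4S,5S,6S,7S,8R,10S,11R)-1,10:4,5-diepoxy-6,11-bis[(2Z)-2-methylbut-2-enoyloxy]germacran-12,8-olide (CNP0219924.1) | C/C=C(/C)C(=O)O[C@H]1[C@@H]2[C@@H](C[C@]3(C)O[C@@H]3CC[C@]3(C)O[C@@H]13)OC(=O)[C@]2(C)OC(=O)/C(C)=C\C | target

**Totals and risks**

Total step count: 8. Longest linear sequence: 8 (steps 1 to 8; 4, 8 and 13 enter as purchased materials).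

The three steps most likely to fail:

The annulation of step 3 is the proposed new step. The carboxylate may be too weak a nucleophile, pyruvic acid may add through carbon or self-condense, the skipped diene may slip into conjugation, or facial control at C8 may be poor (the quinine-derived pseudo-enantiomer is the first thing to try for the last point). The fallback uses known chemistry, sets out from 7 and comes back at 10. Copper-catalysed asymmetric conjugate borylation of 7 (CuCl, NaOtBu, a Josiphos-type bisphosphine chosen for the 4R series, B2pin2, MeOH, THF) takes place at the less hindered C7=C8 arm and gives the β-boryl ketone (4R,7E)-2,8-dimethyl-4-(4,4,5,5-tetramethyl-1,3,2-dioxaborolan-2-yl)dodeca-1,7,11-trien-6-one F1. Oxidation with NaBO3·4H2O gives the β-hydroxy ketone (4R,7E)-4-hydroxy-2,8-dimethyldodeca-1,7,11-trien-6-one F2. Esterification with 8 (DCC, catalytic DMAP, CH2Cl2, 0 °C) gives the pyruvate ester 9, this time isolated. Soft enolisation (MgBr2·OEt2, iPr2NEt, CH2Cl2, −20 °C) closes it by a chelated intramolecular aldol reaction to 10.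

The ring-closing metathesis of step 7 may give oligomers or stall, because initiation at the 1,1-disubstituted olefin is slow and the rigid oxirane and two bulky esters add strain. The fallback closes the ring before the oxirane and the esters exist; it sets out from 11 and comes back at 15. Diol 11 is cyclised with the same ruthenium catalyst at high dilution to the macrocyclic diene diol (1(10)Z,4E,6R,7R,8R,11R)-6,11-dihydroxygermacra-1(10),4-dien-12,8-olide F3. Sharpless epoxidation as in step 5 then gives the macrocyclic epoxy diol (1(10)Z,4S,5S,6S,7R,8R,11R)-4,5-epoxy-6,11-dihydroxygermacr-1(10)-en-12,8-olide F4, and acylation with 13 as in step 6 gives 15.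

In the final epoxidation of step 8 the ring conformation may override the chiral dioxirane and give the C1/C10-epimeric oxirane. The fallback turns that same substrate bias around; it sets out from 15 and comes back at 16. N-Bromosuccinimide in wet THF at 0 °C forms the bromonium ion on the more exposed face, and water opens it at the tertiary C10 from the other side to give the bromohydrin (1S,4S,5S,6S,7S,8R,10S,11R)-1-bromo-4,5-epoxy-10-hydroxy-6,11-bis[(2Z)-2-methylbut-2-enoyloxy]germacran-12,8-olide F5. K2CO3 in dry MeCN closes it with inversion at C1, which puts the oxirane oxygen on the face opposite to direct epoxidation and gives 16.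

Further compounds
F1 | step 3 | (4R,7E)-2,8-dimethyl-4-(4,4,5,5-tetramethyl-1,3,2-dioxaborolan-2-yl)dodeca-1,7,11-trien-6-one | CC1(C)OB(OC1(C)C)[C@H](CC(C)=C)CC(=O)/C=C(\C)CCC=C
F2 | step 3 | (4R,7E)-4-hydroxy-2,8-dimethyldodeca-1,7,11-trien-6-one | O[C@H](CC(C)=C)CC(=O)/C=C(\C)CCC=C
F3 | step 7 | (1(10)Z,4E,6R,7R,8R,11R)-6,11-dihydroxygermacra-1(10),4-dien-12,8-olide | O[C@H]1[C@@H]2[C@@H](C/C(C)=C\CC/C(C)=C/1)OC(=O)[C@]2(C)O
F4 | step 7 | (1(10)Z,4S,5S,6S,7R,8R,11R)-4,5-epoxy-6,11-dihydroxygermacr-1(10)-en-12,8-olide | O[C@H]1[C@@H]2[C@@H](C/C(C)=C\CC[C@]3(C)O[C@@H]13)OC(=O)[C@]2(C)O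
F5 | step 8 | (1S,4S,5S,6S,7S,8R,10S,11R)-1-bromo-4,5-epoxy-10-hydroxy-6,11-bis[(2Z)-2-methylbut-2-enoyloxy]germacran-12,8-olide | C/C=C(/C)C(=O)O[C@H]1[C@@H]2[C@@H](C[C@](C)(O)[C@@H](Br)CC[C@]3(C)O[C@@H]13)OC(=O)[C@]2(C)OC(=O)/C(C)=C\C
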